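The route rests on cutting the bond between C1' of the docosyl chain and C3 of the quinone ring. C3 is the central carbon of the vinylogous acid C2(OH)=C3–C4=O, so the unsubstituted ring behaves as a cyclic 1,3-dicarbonyl C–H acid. C6 belongs to the O-methyl-capped unit C5(OMe)=C6–C1=O and is inert. A three-component organocatalytic reductive alkylation therefore merges 2-hydroxy-5-methoxy-1,4-benzoquinone, docosanal and a Hantzsch ester in one flask. Knoevenagel condensation at C3, then hydride transfer to the resulting quinone methide, gives the target directly at the right oxidation level, without protecting groups. The precursors are the mono-hydrolysed 2,5-dimethoxyquinone and the C22 aldehyde.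

Key step: step 3

Remark: quinone numbering is C1(=O), C2(OH), C3(docosyl), C4(=O), C5(OMe), C6(H), with C1' the ring-bound chain carbon; the target has no stereocentre, and the exocyclic C=C of transient 6 is drawn without geometry because both isomers give the same product on reduction.

Step 1
Reactants: 1 2,5-dimethoxy-1,4-benzoquinone
Product: 3 2-hydroxy-5-methoxy-1,4-benzoquinone, via sodium quinonolate 2 (not isolated)
Conditions: NaOH (1.05 equiv), THF–H2O, 0 °C to 25 °C; then 1 M HCl
Reagents that add atoms: sodium hydroxide, [Na+].[OH-]
Why: Vinylogous ester saponification (addition–elimination of hydroxide at a methoxy-bearing ring carbon of the symmetric quinone) should stop after one methoxy group, because the product is deprotonated at once to the delocalised quinonolate 2, whose charge repels a second hydroxide at this temperature.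

Step 2
Reactants: 4 1-docosanol
Product: 5 docosanal
Conditions: IBX (2-iodoxybenzoic acid, 1.5 equiv), EtOAc, 80 °C; filtration
Reagents that add atoms: none
Why: IBX oxidation of a primary alcohol (hypervalent iodine oxidation) in hot ethyl acetate dissolves the waxy alcohol while the reagent and its spent form stay insoluble, and it should stop at the aldehyde because no aldehyde hydrate is available for further oxidation.

Step 3
Reactants: 3 2-hydroxy-5-methoxy-1,4-benzoquinone; 5 docosanal
Product: 7 3-docosyl-2-hydroxy-5-methoxy-1,4-benzoquinone, via docosylidene trione 6 (not isolated)
Conditions: Hantzsch ester (diethyl 2,6-dimethyl-1,4-dihydropyridine-3,5-dicarboxylate, 1.1 equiv), L-proline (20 mol %), CH2Cl2, 25 °C; work-up in air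
Reagents that add atoms: none
Why: L-Proline activates aldehyde 5 by iminium formation, the enolic carbon C3 of 3 (the central carbon of the C2(OH)=C3–C4=O vinylogous acid) adds to it, and loss of the amine completes a Knoevenagel condensation to the 3-docosylidene-1,2,4-trione 6, an ortho-quinone methide. This strongly electrophilic alkylidene accepts hydride from C4 of the Hantzsch ester at its exocyclic carbon and proton transfer restores the hydroxyquinone chromophore, so the C1'–C3 bond is made and brought to the CH2 level in one operation. The closest known reaction type is the organocatalytic three-component reductive alkylation (Knoevenagel condensation and transfer hydrogenation cascade) of cyclic 1,3-dicarbonyl compounds and of hydroxyquinones such as 2-hydroxy-1,4-naphthoquinone and 2,5-dihydroxy-1,4-benzoquinone with aldehydes. No ring is closed and no stereocentre is created. The step needs site selectivity (C3 over C6), mono-alkylation and chemoselective hydride delivery: the methyl cap on O5 leaves C6 as a non-acidic enol ether carbon, product 7 has no enolic C–H left, and the two oxygen donors lower the reduction potential of the ring so that 6, not a quinone carbonyl, is the best hydride acceptor. The Hantzsch ester, present from the start, should intercept 6 before a second molecule of 3 adds to it, and any hydroquinone formed by over-reduction should be re-oxidised by air on work-up.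

Compound list
1 | 2,5-dimethoxy-1,4-benzoquinone | COC1=CC(=O)C(OC)=CC1=O | starting material
2 | sodium 4-methoxy-3,6-dioxocyclohexa-1,4-dien-1-olate (sodium quinonolate) | [Na+].[O-]C1=CC(=O)C(OC)=CC1=O | intermediate
3 | 2-hydroxy-5-methoxy-1,4-benzoquinone | O=C1C=C(OC)C(=O)C=C1O | intermediate
4 | 1-docosanol | CCCCCCCCCCCCCCCCCCCCCCO | starting material
5 | docosanal | CCCCCCCCCCCCCCCCCCCCCC=O | intermediate
6 | 3-docosylidene-5-methoxycyclohex-5-ene-1,2,4-trione (quinone numbering, docosylidene trione) | CCCCCCCCCCCCCCCCCCCCCC=C1C(=O)C(=O)C=C(OC)C1=O | intermediate
7 | 3-docosyl-2-hydroxy-5-methoxy-1,4-benzoquinone | CCCCCCCCCCCCCCCCCCCCCCC1=C(O)C(=O)C=C(OC)C1=O | target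

Total step count: 3. Longest linear sequence: 2 steps (1 to 3 to 7, or 4 to 5 to 7).

Steps most likely to fail

1. Step 3.
- Risk: The secondary amine may be drained by addition–elimination at the methoxy-bearing C5. Hydride may reach the quinone ring before condensation. The alkylidene may also be trapped by a second quinone molecule faster than by hydride.
- Fallback: The same C1'–C3 bond is made at the arene oxidation level by alkylation of an aryllithium. The detour sets out from 4 and comes back at 7. Alcohol 4 is heated with 48% aqueous HBr and H2SO4 to give 1-bromodocosane F1. Commercial 1,2,4,5-tetramethoxybenzene is deprotonated between two methoxy groups (n-BuLi, TMEDA, THF, 0 °C, directed ortho-metalation) to 2,3,5,6-tetramethoxyphenyllithium F2. This is alkylated with the bromide to 1-docosyl-2,3,5,6-tetramethoxybenzene F3. Oxidative demethylation with (NH4)2Ce(NO3)6 in MeCN–H2O gives 3-docosyl-2,5-dimethoxy-1,4-benzoquinone F4, a single quinone because both para pairs of methoxy groups lead to the same compound. Finally, 70% aqueous HClO4 in THF at 25 °C should hydrolyse only the crowded C2 methoxy group, which the neighbouring chain twists out of conjugation, and so deliver 7.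

2. Step 1.
- Risk: The second methoxy group may also be lost, because the dissolved mono-salt meets hydroxide while the starting quinone is still suspended. The base may also degrade the quinone.
- Fallback: Desymmetrisation is moved behind the C–C bond formation. The detour sets out from 1 and comes back at 7. Excess aqueous NaOH at reflux, then HCl, carries the hydrolysis through to 2,5-dihydroxy-1,4-benzoquinone F5 (also a catalogue compound). The L-proline and Hantzsch ester reductive alkylation with one equivalent of 5 gives 3-docosyl-2,5-dihydroxy-1,4-benzoquinone F6. A vinylogous Fischer esterification (MeOH–CHCl3, cat. H2SO4, 60 °C) should etherify only the C5 hydroxyl next to C6–H, since an ether at C2 would be crowded by the docosyl chain, and gives 7.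

3. Step 2.
- Risk: Conversion of the poorly soluble waxy alcohol may be incomplete. The aldehyde may also be oxidised further or self-condense during isolation.
- Fallback: The aldehyde oxygen is brought in by substitution instead of dehydrogenation. The detour sets out from 4 and comes back at 5. TsCl and pyridine in CH2Cl2 give docosyl 4-methylbenzenesulfonate F7, and a Kornblum oxidation (DMSO, NaHCO3, 150 °C, short heating) converts it into 5.

Further compounds
F1 | step 3 | 1-bromodocosane | CCCCCCCCCCCCCCCCCCCCCCBr
F2 | step 3 | 2,3,5,6-tetramethoxyphenyllithium | [Li]c1c(OC)c(OC)cc(OC)c1OC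
F3 | step 3 | 1-docosyl-2,3,5,6-tetramethoxybenzene | CCCCCCCCCCCCCCCCCCCCCCc1c(OC)c(OC)cc(OC)c1OC
F4 | step 3 | 3-docosyl-2,5-dimethoxy-1,4-benzoquinone | CCCCCCCCCCCCCCCCCCCCCCC1=C(OC)C(=O)C=C(OC)C1=O
F5 | step 1 | 2,5-dihydroxy-1,4-benzoquinone | O=C1C=C(O)C(=O)C=C1O
F6 | step 1 | 3-docosyl-2,5-dihydroxy-1,4-benzoquinone | CCCCCCCCCCCCCCCCCCCCCCC1=C(O)C(=O)C=C(O)C1=O
F7 | step 2 | docosyl 4-methylbenzenesulfonate | CCCCCCCCCCCCCCCCCCCCCCOS(=O)(=O)c1ccc(C)cc1
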